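**Plan**

1. Retrosynthesis: the first cut is the C(sp3)–C(sp2) bond between the last CH2 of the three-carbon arm on the exocyclic alkene of the γ-lactone (ring A) and the methyl-bearing carbon of the neighbouring (E)-trisubstituted alkene. One end is an unhindered primary carbon and the other a vinylic carbon of fixed geometry, so both can be stored as iodides and joined reductively by nickel with the hydroxyl, ring A and the butenolide (ring B) unprotected.
2. Ring A half: next cuts are the exocyclic C=C (Z-selective Still–Gennari-type olefination of a cyclic phosphonate) and the isobutenyl C=C (Wittig on a chiral-pool lactone aldehyde).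
3. Ring B half: next cuts are the butenolide C=C and lactone C–O (Wittig, lactonisation), the CH2–CH(O) bond beside the carbinol (hydrazone alkylation of a dihydroxyacetone unit), the vinylic C–I (hydrozirconation) and the trisubstituted alkene (syn-carbocupration of a butynoate).
4. Forward: ring A is bought and decorated in six steps; the diene chain is grown linearly, attached to the C3 ketone and ring B closed last on that half (ten steps); the halves are united in the final step.
5. Stereochemistry: C-5 (S) of ring A comes from (S)-5-(hydroxymethyl)butyrolactone; the (R)-carbinol from RAMP-hydrazone alkylation; the (Z)-alkylidene from kinetic control in the olefination; both (E)-alkenes from syn-additions to alkynes, carried on with retention.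

Key step: step 17

Remark on the chemistry: the cyclic phosphonate is carried as the mixture of C-3 epimers, which converge because C-3 becomes trigonal in the olefination; the hydrazone C=N geometry is left undefined.

**Route**

Step 1
Reactants: 1 (5S)-5-(hydroxymethyl)oxolan-2-one
Product: 2 (2S)-5-oxooxolane-2-carbaldehyde
Conditions: Dess–Martin periodinane, CH2Cl2, 0 °C to rt; used crude
Reagents that add atoms: none
Why: Dess–Martin oxidation of the primary alcohol stops at the aldehyde under neutral, non-enolising conditions, so the α-alkoxy stereocentre (the future C-5, S) should be untouched.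

Step 2
Reactants: 2 (2S)-5-oxooxolane-2-carbaldehyde
Product: 3 (5S)-5-(2-methylprop-1-en-1-yl)oxolan-2-one
Conditions: i-PrPPh3I, KN(SiMe3)2, THF, 0 °C; then 2, −78 °C to 0 °C
Reagents that add atoms: isopropyltriphenylphosphonium iodide, CC(C)[P+](c1ccccc1)(c1ccccc1)c1ccccc1.[I-]
Why: Wittig olefination with the non-stabilised isopropylidene ylide takes the aldehyde far faster than the lactone carbonyl, and cold addition of the aldehyde to the preformed ylide should keep the stereocentre from enolising.

Step 3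
Reactants: 3 (5S)-5-(2-methylprop-1-en-1-yl)oxolan-2-one
Product: 5 (5S)-3-[bis(2,2,2-trifluoroethoxy)phosphoryl]-5-(2-methylprop-1-en-1-yl)oxolan-2-one, via enol phosphate 4 (not isolated)
Conditions: LiN(i-Pr)2 (2.3 equiv), THF, −78 °C; (CF3CH2O)2P(O)Cl, −78 °C to rt; 1 M HCl quench
Reagents that add atoms: bis(2,2,2-trifluoroethyl) phosphorochloridate, O=P(Cl)(OCC(F)(F)F)OCC(F)(F)F
Why: O-phosphorylation of the lactone enolate followed by base-induced 1,3-migration of phosphorus from oxygen to carbon (vinyl phosphate to α-phosphono lactone rearrangement) should install the electron-poor phosphonate at C-3 without touching C-5.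

Step 4
Reactants: 5 (5S)-3-[bis(2,2,2-trifluoroethoxy)phosphoryl]-5-(2-methylprop-1-en-1-yl)oxolan-2-one; 6 3-[(tert-butyldimethylsilyl)oxy]propanal
Product: 7 (3Z,5S)-3-{3-[(tert-butyldimethylsilyl)oxy]propylidene}-5-(2-methylprop-1-en-1-yl)oxolan-2-one
Conditions: KN(SiMe3)2, 18-crown-6, THF, −78 °C; then 6, −78 °C, cold quench
Reagents that add atoms: none
Why: Still–Gennari-type Horner–Wadsworth–Emmons olefination, in which the electron-poor phosphonate and the crown-separated potassium ion make the addition irreversible, so that kinetic collapse should place the new chain cis to the lactone carbonyl (Z).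

Step 5
Reactants: 7 (3Z,5S)-3-{3-[(tert-butyldimethylsilyl)oxy]propylidene}-5-(2-methylprop-1-en-1-yl)oxolan-2-one
Product: 8 (3Z,5S)-3-(3-hydroxypropylidene)-5-(2-methylprop-1-en-1-yl)oxolan-2-one
Conditions: HF·pyridine, pyridine, THF, 0 °C; used at once
Reagents that add atoms: none
Why: Fluoride-mediated silyl ether cleavage under buffered, weakly acidic conditions should spare the allylic lactone C–O bond and the (Z)-alkene, and immediate use avoids acyl transfer to the cis-disposed primary hydroxyl.

Step 6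
Reactants: 8 (3Z,5S)-3-(3-hydroxypropylidene)-5-(2-methylprop-1-en-1-yl)oxolan-2-one
Product: 9 (3Z,5S)-3-(3-iodopropylidene)-5-(2-methylprop-1-en-1-yl)oxolan-2-one
Conditions: I2, PPh3, imidazole, CH2Cl2, 0 °C, dark
Reagents that add atoms: iodine, II
Why: Appel iodination replaces the primary hydroxyl by SN2 under neutral conditions that should leave ring A and both alkenes unchanged.

Step 7
Reactants: 10 pent-3-yn-1-ol
Product: 11 5-bromopent-2-yne
Conditions: CBr4, PPh3, CH2Cl2, 0 °C
Reagents that add atoms: carbon tetrabromide, BrC(Br)(Br)Br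
Why: Appel bromination of a primary homopropargylic alcohol proceeds by SN2 without affecting the internal alkyne.

Step 8
Reactants: 11 5-bromopent-2-yne; 12 ethyl but-2-ynoate
Product: 16 ethyl (2E)-3-methylnon-2-en-7-ynoate, via pent-3-yn-1-ylmagnesium bromide 13 (not isolated), via pent-3-yn-1-ylcopper 14 (not isolated), via alkenylcopper adduct 15 (not isolated)
Conditions: Mg, THF, rt; CuBr·SMe2, THF, −78 °C; then 12, −78 °C; aq. NH4Cl at −78 °C
Reagents that add atoms: none
Why: syn-Carbocupration of the ynoate at −78 °C followed by cold protonation puts the incoming chain trans to the ester, which fixes the (E)-trisubstituted alkene, while the internal alkyne of the nucleophile is inert.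

Step 9
Reactants: 16 ethyl (2E)-3-methylnon-2-en-7-ynoate
Product: 17 (2E)-3-methylnon-2-en-7-yn-1-ol
Conditions: i-Bu2AlH (2.2 equiv), CH2Cl2, −78 °C to 0 °C; aq. potassium sodium tartrate
Reagents that add atoms: none
Why: 1,2-Reduction of the conjugated ester by the aluminium hydride gives the allylic alcohol without touching either the alkene geometry or the alkyne.

Step 10
Reactants: 17 (2E)-3-methylnon-2-en-7-yn-1-ol
Product: 19 (2E,6E)-7-iodo-3-methylocta-2,6-dien-1-ol, via alkenylzirconocene 18 (not isolated)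
Conditions: Cp2Zr(H)Cl (3 equiv), THF, rt then 50 °C; I2, THF, 0 °C
Reagents that add atoms: iodine, II
Why: syn-Hydrozirconation of the 2-alkyne with excess hydride and warming should equilibrate zirconium to the less hindered methyl-bearing carbon, and iodinolysis with retention gives the (E)-2-iodoalkene; the hydroxyl only consumes one equivalent as its alkoxide.

Step 11
Reactants: 19 (2E,6E)-7-iodo-3-methylocta-2,6-dien-1-ol
Product: 20 (2E,6E)-1-bromo-7-iodo-3-methylocta-2,6-diene
Conditions: CBr4, PPh3, CH2Cl2, −20 °C to 0 °C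
Reagents that add atoms: carbon tetrabromide, BrC(Br)(Br)Br
Why: Appel bromination of a primary allylic alcohol at low temperature should proceed by SN2 without allylic transposition, as with geraniol-type alcohols.

Step 12
Reactants: 21 2,2-dimethyl-1,3-dioxan-5-one; 22 (2R)-1-amino-2-(methoxymethyl)pyrrolidine (RAMP)
Product: 23 (2R)-N-(2,2-dimethyl-1,3-dioxan-5-ylidene)-2-(methoxymethyl)pyrrolidin-1-amine
Conditions: benzene, 4 Å molecular sieves, reflux
Reagents that add atoms: none
Why: Condensation of the hydrazine with the activated ketone gives the chiral hydrazone, a dihydroxyacetone equivalent ready for Enders alkylation.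

Step 13
Reactants: 23 (2R)-N-(2,2-dimethyl-1,3-dioxan-5-ylidene)-2-(methoxymethyl)pyrrolidin-1-amine; 20 (2E,6E)-1-bromo-7-iodo-3-methylocta-2,6-diene
Product: 25 (2R)-N-[(4R)-4-[(2E,6E)-7-iodo-3-methylocta-2,6-dien-1-yl]-2,2-dimethyl-1,3-dioxan-5-ylidene]-2-(methoxymethyl)pyrrolidin-1-amine, via lithium azaenolate 24 (not isolated)
Conditions: t-BuLi (1.05 equiv), THF, −78 °C; then 20, −100 °C to rt
Reagents that add atoms: none
Why: Enders RAMP-hydrazone alkylation, in which the methoxymethyl-chelated lithium azaenolate is attacked by the allylic bromide on its open face, which for the (R)-auxiliary should give the (4R) centre (the future (R)-carbinol); SN2 at the primary allylic carbon spares the C–I bond.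

Step 14
Reactants: 25 (2R)-N-[(4R)-4-[(2E,6E)-7-iodo-3-methylocta-2,6-dien-1-yl]-2,2-dimethyl-1,3-dioxan-5-ylidene]-2-(methoxymethyl)pyrrolidin-1-amine
Product: 26 (4R)-4-[(2E,6E)-7-iodo-3-methylocta-2,6-dien-1-yl]-2,2-dimethyl-1,3-dioxan-5-one
Conditions: saturated aq. oxalic acid, Et2O, rt
Reagents that add atoms: water, O
Why: Biphasic oxalic acid hydrolysis of the hydrazone is mild enough to leave the acetonide and the α-stereocentre intact and returns the auxiliary.

Step 15
Reactants: 26 (4R)-4-[(2E,6E)-7-iodo-3-methylocta-2,6-dien-1-yl]-2,2-dimethyl-1,3-dioxan-5-one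
Product: 27 methyl (2E)-2-[(4R)-4-[(2E,6E)-7-iodo-3-methylocta-2,6-dien-1-yl]-2,2-dimethyl-1,3-dioxan-5-ylidene]acetate
Conditions: Ph3P=CHCO2Me, toluene, rt to 40 °C
Reagents that add atoms: methyl (triphenylphosphoranylidene)acetate, COC(=O)C=P(c1ccccc1)(c1ccccc1)c1ccccc1
Why: Wittig olefination of the doubly α-oxygenated ketone with a stabilised, weakly basic ylide should turn the ester away from the substituted C-4 toward C-6 (E) by allylic strain, the geometry needed for the primary hydroxyl to lactonise later.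

Step 16
Reactants: 27 methyl (2E)-2-[(4R)-4-[(2E,6E)-7-iodo-3-methylocta-2,6-dien-1-yl]-2,2-dimethyl-1,3-dioxan-5-ylidene]acetate
Product: 29 4-[(1R,3E,7E)-1-hydroxy-8-iodo-4-methylnona-3,7-dien-1-yl]furan-2(5H)-one, via dihydroxy ester 28 (not isolated)
Conditions: TsOH·H2O (cat.), MeOH, rt
Reagents that add atoms: none
Why: Acid-catalysed transketalisation frees the 1,3-diol and the primary hydroxyl, cis to the ester, closes ring B by 5-exo-trig lactonisation, while the secondary carbinol is trans to the ester and cannot reach it.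

Step 17
Reactants: 9 (3Z,5S)-3-(3-iodopropylidene)-5-(2-methylprop-1-en-1-yl)oxolan-2-one; 29 4-[(1R,3E,7E)-1-hydroxy-8-iodo-4-methylnona-3,7-dien-1-yl]furan-2(5H)-one
Product: 30 (3Z,5S)-3-[(4E,8E,11R)-11-hydroxy-4,8-dimethyl-11-(5-oxo-2,5-dihydrofuran-3-yl)undeca-4,8-dien-1-ylidene]-5-(2-methylprop-1-en-1-yl)oxolan-2-one
Conditions: NiI2 (15 mol %), 4,4′-di-tert-butyl-2,2′-bipyridine (15 mol %), Zn dust (2.5 equiv), NaI (0.5 equiv), DMA, 0.3 M, 30 °C; 9 in 1.4-fold excess
Reagents that add atoms: none
Why: Nickel-catalysed reductive cross-electrophile coupling: zerovalent nickel inserts into the C(sp2)–I bond of 29 with retention, monovalent nickel abstracts iodine from 9 to give the primary alkyl radical, the divalent alkenylnickel captures it, and the trivalent nickel so formed reductively eliminates the C(sp3)–C(sp2) bond while zinc returns the catalyst. The closest known reaction type is the nickel/bipyridine-catalysed reductive coupling of alkenyl halides with unactivated primary alkyl halides, applied here to two fully functionalised halves. No ring is closed and no stereocentre is formed; both stereocentres, set earlier, are remote from the reacting carbons. Cross-coupling over homo-coupling is secured by the different hybridisation of the two iodide-bearing carbons (two-electron oxidative addition at the sp2 carbon, halogen-atom abstraction at the sp3 carbon), and the (E) geometry is kept because the alkenylnickel intermediate is configurationally stable. The free hydroxyl, both lactones and the allylic C–O bond of ring A should be left alone because the catalyst is consumed faster by the two C–I bonds, and the trisubstituted conjugated alkenes are poor radical acceptors. The (Z)-alkylidene survives only if nickel captures the homoallylic radical faster than it closes reversibly in a 3-exo mode onto the unsaturated lactone, which is why a high catalyst loading and concentration are specified.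

**Compound list**

1 | (5S)-5-(hydroxymethyl)oxolan-2-one | OC[C@@H]1CCC(=O)O1 | starting material
2 | (2S)-5-oxooxolane-2-carbaldehyde | O=C[C@@H]1CCC(=O)O1 | intermediate
3 | (5S)-5-(2-methylprop-1-en-1-yl)oxolan-2-one | CC(C)=C[C@@H]1CCC(=O)O1 | intermediate
4 | (2S)-2-(2-methylprop-1-en-1-yl)-2,3-dihydrofuran-5-yl bis(2,2,2-trifluoroethyl) phosphate | CC(C)=C[C@@H]1CC=C(OP(=O)(OCC(F)(F)F)OCC(F)(F)F)O1 | intermediate
5 | (5S)-3-[bis(2,2,2-trifluoroethoxy)phosphoryl]-5-(2-methylprop-1-en-1-yl)oxolan-2-one (both C-3 epimers) | CC(C)=C[C@@H]1CC(P(=O)(OCC(F)(F)F)OCC(F)(F)F)C(=O)O1 | intermediate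
6 | 3-[(tert-butyldimethylsilyl)oxy]propanal | O=CCCO[Si](C)(C)C(C)(C)C | starting material
7 | (3Z,5S)-3-{3-[(tert-butyldimethylsilyl)oxy]propylidene}-5-(2-methylprop-1-en-1-yl)oxolan-2-one | CC(C)=C[C@@H]1C/C(=C/CCO[Si](C)(C)C(C)(C)C)C(=O)O1 | intermediate
8 | (3Z,5S)-3-(3-hydroxypropylidene)-5-(2-methylprop-1-en-1-yl)oxolan-2-one | CC(C)=C[C@@H]1C/C(=C/CCO)C(=O)O1 | intermediate
9 | (3Z,5S)-3-(3-iodopropylidene)-5-(2-methylprop-1-en-1-yl)oxolan-2-one | CC(C)=C[C@@H]1C/C(=C/CCI)C(=O)O1 | intermediate
10 | pent-3-yn-1-ol | CC#CCCO | starting material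
11 | 5-bromopent-2-yne | CC#CCCBr | intermediate
12 | ethyl but-2-ynoate | CC#CC(=O)OCC | starting material
13 | pent-3-yn-1-ylmagnesium bromide | CC#CCC[Mg]Br | intermediate
14 | pent-3-yn-1-ylcopper | CC#CCC[Cu] | intermediate
15 | ethyl (2Z)-2-cuprio-3-methylnon-2-en-7-ynoate | CC#CCC/C(C)=C(\[Cu])C(=O)OCC | intermediate
16 | ethyl (2E)-3-methylnon-2-en-7-ynoate | CC#CCC/C(C)=C/C(=O)OCC | intermediate
17 | (2E)-3-methylnon-2-en-7-yn-1-ol | CC#CCC/C(C)=C/CO | intermediate
18 | (2E,6E)-2-[chlorobis(cyclopentadienyl)zirconio]-6-methylocta-2,6-dien-8-yl chlorobis(cyclopentadienyl)zirconium oxide (alkenylzirconocene of the zirconium alkoxide) | C/C(=C\CC/C(C)=C/CO[Zr](Cl)(C1C=CC=C1)C1C=CC=C1)[Zr](Cl)(C1C=CC=C1)C1C=CC=C1 | intermediate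
19 | (2E,6E)-7-iodo-3-methylocta-2,6-dien-1-ol | C/C(I)=C\CC/C(C)=C/CO | intermediate
20 | (2E,6E)-1-bromo-7-iodo-3-methylocta-2,6-diene | C/C(I)=C\CC/C(C)=C/CBr | intermediate
21 | 2,2-dimethyl-1,3-dioxan-5-one | CC1(C)OCC(=O)CO1 | starting material
22 | (2R)-1-amino-2-(methoxymethyl)pyrrolidine (RAMP) | COC[C@H]1CCCN1N | starting material
23 | (2R)-N-(2,2-dimethyl-1,3-dioxan-5-ylidene)-2-(methoxymethyl)pyrrolidin-1-amine | CC1(C)OCC(=NN2CCC[C@@H]2COC)CO1 | intermediate
24 | lithium azaenolate of 23 | CC1(C)OCC(N([Li])N2CCC[C@@H]2COC)=CO1 | intermediate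
25 | (2R)-N-[(4R)-4-[(2E,6E)-7-iodo-3-methylocta-2,6-dien-1-yl]-2,2-dimethyl-1,3-dioxan-5-ylidene]-2-(methoxymethyl)pyrrolidin-1-amine | C/C(I)=C\CC/C(C)=C/C[C@H]1OC(C)(C)OCC1=NN1CCC[C@@H]1COC | intermediate
26 | (4R)-4-[(2E,6E)-7-iodo-3-methylocta-2,6-dien-1-yl]-2,2-dimethyl-1,3-dioxan-5-one | C/C(I)=C\CC/C(C)=C/C[C@H]1OC(C)(C)OCC1=O | intermediate
27 | methyl (2E)-2-[(4R)-4-[(2E,6E)-7-iodo-3-methylocta-2,6-dien-1-yl]-2,2-dimethyl-1,3-dioxan-5-ylidene]acetate | C/C(I)=C\CC/C(C)=C/C[C@H]1OC(C)(C)OC/C1=C\C(=O)OC | intermediate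
28 | methyl (2E,4R,6E,10E)-4-hydroxy-3-(hydroxymethyl)-11-iodo-7-methyldodeca-2,6,10-trienoate | C/C(I)=C\CC/C(C)=C/C[C@@H](O)/C(CO)=C/C(=O)OC | intermediate
29 | 4-[(1R,3E,7E)-1-hydroxy-8-iodo-4-methylnona-3,7-dien-1-yl]furan-2(5H)-one | C/C(I)=C\CC/C(C)=C/C[C@@H](O)C1=CC(=O)OC1 | intermediate
30 | (3Z,5S)-3-[(4E,8E,11R)-11-hydroxy-4,8-dimethyl-11-(5-oxo-2,5-dihydrofuran-3-yl)undeca-4,8-dien-1-ylidene]-5-(2-methylprop-1-en-1-yl)oxolan-2-one | CC(C)=C[C@@H]1C/C(=C/CC/C(C)=C/CC/C(C)=C/C[C@@H](O)C2=CC(=O)OC2)C(=O)O1 | target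

**Count**

Total steps: 17. Longest linear sequence: 10 steps (steps 7–11 and 13–17, from 10).

**Steps most likely to fail**

Step 17. The homoallylic radical from 9 may close reversibly in a 3-exo mode onto the unsaturated lactone before nickel captures it, which would erode the (Z)-alkylidene geometry; radical addition to the conjugated lactones and homo-coupling are further losses. The fallback replaces the radical union by a polar organozinc coupling at the same bond; it sets out from 9 and 29 and returns at 30. Zinc insertion into 9 (Zn dust, LiCl, THF, rt) gives {3-[(3Z,5S)-5-(2-methylprop-1-en-1-yl)-2-oxooxolan-3-ylidene]propyl}zinc iodide F1. Alcohol 29 is silylated (Et3SiCl, imidazole, CH2Cl2) to its triethylsilyl ether F2 so that it does not protonate the zinc reagent. Negishi coupling of the two (Pd(OAc)2, SPhos, THF, rt) gives the triethylsilyl ether of the target F3, and HF·pyridine then frees 30.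

Step 4. The cyclic phosphonate may give poor facial control in the addition, or the product may drift to the more stable (E)-alkylidene lactone under the basic conditions. The fallback makes the (Z)-alkene on an open chain before ring A is re-closed; it sets out from 3 and returns at 8.
- Lactone 3 is saponified (KOH, aq. MeOH) to potassium (4S)-4-hydroxy-6-methylhept-5-enoate F4.
- Silylation on both oxygens (t-BuMe2SiCl, imidazole, DMF) gives tert-butyldimethylsilyl (4S)-4-[(tert-butyldimethylsilyl)oxy]-6-methylhept-5-enoate F5.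
- Selective hydrolysis of the silyl ester (K2CO3, aq. MeOH/THF) gives (4S)-4-[(tert-butyldimethylsilyl)oxy]-6-methylhept-5-enoic acid F6.
- Methylation (Me3SiCHN2, MeOH/toluene) gives methyl (4S)-4-[(tert-butyldimethylsilyl)oxy]-6-methylhept-5-enoate F7.
- C-Phosphorylation as in step 3 gives methyl (4S)-2-[bis(2,2,2-trifluoroethoxy)phosphoryl]-4-[(tert-butyldimethylsilyl)oxy]-6-methylhept-5-enoate F8.
- Still–Gennari olefination with 6 (KN(SiMe3)2, 18-crown-6, THF, −78 °C) gives methyl (2Z)-5-[(tert-butyldimethylsilyl)oxy]-2-[(2S)-2-[(tert-butyldimethylsilyl)oxy]-4-methylpent-3-en-1-yl]pent-2-enoate F9.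
- HF·pyridine removes both silyl groups and the freed secondary hydroxyl closes the five-membered lactone, giving 8.

Step 15. The ester may turn toward the substituted C-4, or the α-alkoxy ketone may epimerise; the first would lead the wrong hydroxyl to lactonise in step 16. The fallback closes ring B by metathesis, so that olefin geometry no longer decides which hydroxyl closes the ring; it sets out from 26 and returns at 29.
- Non-basic methylenation of 26 (Cp2TiMe2, toluene, 65 °C) gives (4R)-4-[(2E,6E)-7-iodo-3-methylocta-2,6-dien-1-yl]-2,2-dimethyl-5-methylidene-1,3-dioxane F10.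
- Acetonide removal (TsOH·H2O, MeOH) gives (3R,5E,9E)-10-iodo-6-methyl-2-methylideneundeca-5,9-diene-1,3-diol F11.
- Selective acylation of the primary hydroxyl (acryloyl chloride, 2,4,6-collidine, CH2Cl2, −78 °C) gives (3R,5E,9E)-3-hydroxy-10-iodo-6-methyl-2-methylideneundeca-5,9-dien-1-yl prop-2-enoate F12.
- Ring-closing metathesis (second-generation Grubbs catalyst, CH2Cl2, 40 °C) gives 29.

**Further compounds**

F1 | step 17 | {3-[(3Z,5S)-5-(2-methylprop-1-en-1-yl)-2-oxooxolan-3-ylidene]propyl}zinc iodide | CC(C)=C[C@@H]1C/C(=C/CC[Zn]I)C(=O)O1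
F2 | step 17 | 4-[(1R,3E,7E)-8-iodo-4-methyl-1-[(triethylsilyl)oxy]nona-3,7-dien-1-yl]furan-2(5H)-one | C/C(I)=C\CC/C(C)=C/C[C@@H](O[Si](CC)(CC)CC)C1=CC(=O)OC1
F3 | step 17 | (3Z,5S)-3-[(4E,8E,11R)-4,8-dimethyl-11-(5-oxo-2,5-dihydrofuran-3-yl)-11-[(triethylsilyl)oxy]undeca-4,8-dien-1-ylidene]-5-(2-methylprop-1-en-1-yl)oxolan-2-one | CC(C)=C[C@@H]1C/C(=C/CC/C(C)=C/CC/C(C)=C/C[C@@H](O[Si](CC)(CC)CC)C2=CC(=O)OC2)C(=O)O1
F4 | step 4 | potassium (4S)-4-hydroxy-6-methylhept-5-enoate | [K+].[O-]C(=O)CC[C@H](O)C=C(C)C
F5 | step 4 | tert-butyldimethylsilyl (4S)-4-[(tert-butyldimethylsilyl)oxy]-6-methylhept-5-enoate | CC(C)=C[C@H](CCC(=O)O[Si](C)(C)C(C)(C)C)O[Si](C)(C)C(C)(C)C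
F6 | step 4 | (4S)-4-[(tert-butyldimethylsilyl)oxy]-6-methylhept-5-enoic acid | CC(C)=C[C@H](CCC(=O)O)O[Si](C)(C)C(C)(C)C
F7 | step 4 | methyl (4S)-4-[(tert-butyldimethylsilyl)oxy]-6-methylhept-5-enoate | CC(C)=C[C@H](CCC(=O)OC)O[Si](C)(C)C(C)(C)C
F8 | step 4 | methyl (4S)-2-[bis(2,2,2-trifluoroethoxy)phosphoryl]-4-[(tert-butyldimethylsilyl)oxy]-6-methylhept-5-enoate | CC(C)=C[C@H](CC(C(=O)OC)P(=O)(OCC(F)(F)F)OCC(F)(F)F)O[Si](C)(C)C(C)(C)C
F9 | step 4 | methyl (2Z)-5-[(tert-butyldimethylsilyl)oxy]-2-[(2S)-2-[(tert-butyldimethylsilyl)oxy]-4-methylpent-3-en-1-yl]pent-2-enoate | CC(C)=C[C@H](C/C(C(=O)OC)=C/CCO[Si](C)(C)C(C)(C)C)O[Si](C)(C)C(C)(C)C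
F10 | step 15 | (4R)-4-[(2E,6E)-7-iodo-3-methylocta-2,6-dien-1-yl]-2,2-dimethyl-5-methylidene-1,3-dioxane | C/C(I)=C\CC/C(C)=C/C[C@H]1OC(C)(C)OCC1=C
F11 | step 15 | (3R,5E,9E)-10-iodo-6-methyl-2-methylideneundeca-5,9-diene-1,3-diol | C/C(I)=C\CC/C(C)=C/C[C@@H](O)C(=C)CO
F12 | step 15 | (3R,5E,9E)-3-hydroxy-10-iodo-6-methyl-2-methylideneundeca-5,9-dien-1-yl prop-2-enoate | C/C(I)=C\CC/C(C)=C/C[C@@H](O)C(=C)COC(=O)C=C
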